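**Retrosynthetic overview**
- The strategy rests on ring A: oxygen at C1 and at C5 are meta to each other, with H on C6 between them and the C14 chain on C3. This is the pattern left when a nucleophile adds to a 3-alkoxyaryne.
- Target 23 ⇐ trimethyl ether 22 (cleavage of three O–Me bonds) ⇐ phenol/ortho-silylaryl triflate 20, by addition of the ring B C1' phenoxide to a C5≡C6 aryne of ring A flanked by the C1 methoxy group.
- 20 ⇐ carbamate 13, by directed ortho-silylation at C6, carbamate-to-triflate exchange and debenzylation.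
- 13 ⇐ ring B bromide 6 + 1,13-tetradecadiene 7 + 3-bromo-5-methoxyphenol 10 (two B-alkyl Suzuki couplings); 6 ⇐ 2-hydroxy-5-methoxybenzaldehyde 1.
- Rings A and B are bought; the only ring formed is the 21-membered macrocycle, closed in step 11.

Key step: step 11

Remark: the target has no stereocentre. Ring A is numbered C1 (OH), C3 (chain), C5 (ether O); ring B is numbered C1' (ether O), C2' (OH), C3' (chain), C5' (OH).

**Step 1**
Reactants: 1 2-hydroxy-5-methoxybenzaldehyde
Product: 2 3-bromo-2-hydroxy-5-methoxybenzaldehyde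
Conditions: Br2, NaOAc, AcOH, rt
Reagents that add atoms: bromine, BrBr
Why: Electrophilic aromatic bromination should go ortho to the free phenol (its para position carries OMe), at the one site that is also meta to the deactivating formyl group.

**Step 2**
Reactants: 2 3-bromo-2-hydroxy-5-methoxybenzaldehyde
Product: 3 3-bromo-2,5-dimethoxybenzaldehyde
Conditions: MeI, K2CO3, DMF, 40 °C
Reagents that add atoms: iodomethane, CI
Why: Williamson O-methylation of the phenoxide fixes the future C2' oxygen as its methyl ether.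

**Step 3**
Reactants: 3 3-bromo-2,5-dimethoxybenzaldehyde
Product: 5 3-bromo-2,5-dimethoxyphenol, via 3-bromo-2,5-dimethoxyphenyl formate 4 (not isolated)
Conditions: mCPBA, CH2Cl2, rt; then MeOH, K2CO3 (cat.), rt
Reagents that add atoms: 3-chloroperbenzoic acid, O=C(OO)c1cccc(Cl)c1
Why: Dakin-type Baeyer–Villiger oxidation, in which the electron-rich ortho-methoxyaryl group migrates in preference to hydride, gives the aryl formate, and methanolysis should release the phenol.

**Step 4**
Reactants: 5 3-bromo-2,5-dimethoxyphenol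
Product: 6 1-(benzyloxy)-3-bromo-2,5-dimethoxybenzene
Conditions: BnBr, K2CO3, DMF, rt
Reagents that add atoms: benzyl bromide, BrCc1ccccc1
Why: Williamson benzylation masks the ring B phenol with a group that withstands aqueous base, boranes and butyllithium and is later removed without fluoride or base.

**Step 5**
Reactants: 7 1,13-tetradecadiene; 6 1-(benzyloxy)-3-bromo-2,5-dimethoxybenzene
Product: 9 1-(benzyloxy)-2,5-dimethoxy-3-(tetradec-13-en-1-yl)benzene, via B-(tetradec-13-en-1-yl)-9-BBN 8 (not isolated)
Conditions: 7 (3 equiv), 9-BBN (1 equiv), THF, 0 °C to rt; then 6 (0.8 equiv), Pd(dppf)Cl2 (5 mol%), 3 M aq. NaOH, THF, 65 °C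
Reagents that add atoms: none
Why: Anti-Markovnikov hydroboration of one terminal alkene of the diene, held in excess so that mono-addition dominates, followed by B-alkyl Suzuki–Miyaura coupling should attach the chain at C3' and leave the far alkene untouched.

**Step 6**
Reactants: 9 1-(benzyloxy)-2,5-dimethoxy-3-(tetradec-13-en-1-yl)benzene; 10 3-bromo-5-methoxyphenol
Product: 12 3-{14-[3-(benzyloxy)-2,5-dimethoxyphenyl]tetradecyl}-5-methoxyphenol, via ring B tetradecyl-9-BBN 11 (not isolated)
Conditions: 9-BBN (1.3 equiv), THF, rt; then 10, Pd(dppf)Cl2 (5 mol%), 3 M aq. NaOH (4 equiv), THF, 65 °C; acidic work-up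
Reagents that add atoms: none
Why: A second hydroboration and B-alkyl Suzuki–Miyaura coupling should complete the C14 tether; the bromophenol couples as its phenoxide once an extra equivalent of base is supplied.

**Step 7**
Reactants: 12 3-{14-[3-(benzyloxy)-2,5-dimethoxyphenyl]tetradecyl}-5-methoxyphenol
Product: 13 3-{14-[3-(benzyloxy)-2,5-dimethoxyphenyl]tetradecyl}-5-methoxyphenyl N-isopropylcarbamate
Conditions: i-PrNCO, Et3N (cat.), CH2Cl2, rt
Reagents that add atoms: isopropyl isocyanate, CC(C)N=C=O
Why: Base-catalysed addition of the ring A phenol to the isocyanate installs a strong ortho-directing group that can later be removed under mild, fluoride-free conditions.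

**Step 8**
Reactants: 13 3-{14-[3-(benzyloxy)-2,5-dimethoxyphenyl]tetradecyl}-5-methoxyphenyl N-isopropylcarbamate
Product: 17 5-{14-[3-(benzyloxy)-2,5-dimethoxyphenyl]tetradecyl}-3-methoxy-2-(trimethylsilyl)phenyl N-isopropylcarbamate, via N-TBS carbamate 14 (not isolated), via aryllithium 15 (not isolated), via N-TBS C-TMS carbamate 16 (not isolated)
Conditions: TBSOTf (1.1 equiv), TMEDA, Et2O, 0 °C to rt; then n-BuLi (1.5 equiv), TMEDA, −78 °C; TMSCl, −78 °C to rt; aq. acid work-up
Reagents that add atoms: chlorotrimethylsilane, C[Si](C)(C)Cl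
Why: In situ N-silylation makes the carbamate tertiary, and directed ortho-metalation then takes place at the ring A carbon flanked by the carbamate and methoxy oxygens, which at −78 °C should lithiate far faster than the ether-only site of ring B; silyl quench and hydrolysis of the N–Si bond follow.

**Step 9**
Reactants: 17 5-{14-[3-(benzyloxy)-2,5-dimethoxyphenyl]tetradecyl}-3-methoxy-2-(trimethylsilyl)phenyl N-isopropylcarbamate
Product: 19 5-{14-[3-(benzyloxy)-2,5-dimethoxyphenyl]tetradecyl}-3-methoxy-2-(trimethylsilyl)phenyl trifluoromethanesulfonate, via 2-silylphenol 18 (not isolated)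
Conditions: DBU, Et2NH, MeCN, 40 °C; then PhNTf2, rt
Reagents that add atoms: N-phenylbis(trifluoromethanesulfonimide), O=S(=O)(N(c1ccccc1)S(=O)(=O)C(F)(F)F)C(F)(F)F
Why: E1cB cleavage of the N–H carbamate (the isocyanate is scavenged by diethylamine) frees the phenoxide, which is triflated in the same flask by triflyl transfer, with no fluoride present to trigger the aryne early.

**Step 10**
Reactants: 19 5-{14-[3-(benzyloxy)-2,5-dimethoxyphenyl]tetradecyl}-3-methoxy-2-(trimethylsilyl)phenyl trifluoromethanesulfonate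
Product: 20 5-[14-(3-hydroxy-2,5-dimethoxyphenyl)tetradecyl]-3-methoxy-2-(trimethylsilyl)phenyl trifluoromethanesulfonate
Conditions: H2 (1 atm), Pd/C, EtOAc, rt
Reagents that add atoms: none
Why: Catalytic hydrogenolysis of the aryl benzyl ether under neutral conditions should spare the aryl–silicon bond and the triflate, which is shielded by the neighbouring trimethylsilyl group.

**Step 11**
Reactants: 20 5-[14-(3-hydroxy-2,5-dimethoxyphenyl)tetradecyl]-3-methoxy-2-(trimethylsilyl)phenyl trifluoromethanesulfonate
Product: 22 trimethyl ether of the target macrocycle (OMe on C1 of ring A and on C2' and C5' of ring B), via aryne cesium phenoxide 21 (not isolated)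
Conditions: anhydrous CsF (5 equiv), MeCN, 50 °C; 20 added by syringe pump over 12 h, final concentration about 1 mM
Reagents that add atoms: none
Why: CsF first turns the ring B phenol into its cesium phenoxide and then attacks the trimethylsilyl group, so that triflate departs and aryne 21 forms with its strained triple bond between C5 and C6 of ring A; the phenoxide oxygen adds in the ring plane to C5, and the aryl anion left at C6 takes up the proton released from the phenol or one from acetonitrile. The closest known reaction is the intermolecular CsF-mediated O-arylation of phenols with ortho-silylaryl triflates in acetonitrile; the ring-closing version over a fourteen-carbon tether extends it and relies on slow addition at high dilution. The 21-membered ring is closed by this single C–O bond formation, formally a 21-exo-dig attack in which C6 stays outside the new ring, and the flexible polymethylene chain should leave the ring unstrained. No stereocentre is created. The step needs addition at C5 and not at C6, and the methoxy group on C1 secures this: its inductive pull distorts the aryne so that C5 is the flatter, more electrophilic carbon and the negative charge develops at C6 next to the C–O bond, as in additions to 3-alkoxyarynes generally. It also needs cyclisation to outrun oligomerisation and capture of the aryne by fluoride or water, which the low stationary concentration, dry conditions and the high aryne affinity of a phenoxide should provide.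

**Step 12**
Reactants: 22 trimethyl ether of the target macrocycle
Product: 23 target macrocycle CNP0393720.0
Conditions: BBr3 (6 equiv), CH2Cl2, −78 °C to rt; aqueous work-up under argon with Na2S2O4 wash
Reagents that add atoms: none
Why: Lewis-acid-mediated cleavage of the three aryl methyl ethers by BBr3 proceeds by bromide attack on the methyl groups, whereas the diaryl ether has no carbon open to such attack and should survive; the reducing work-up guards the ring B hydroquinone against air oxidation.

**Compound list**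
1 | 2-hydroxy-5-methoxybenzaldehyde | COc1ccc(O)c(C=O)c1 | starting material
2 | 3-bromo-2-hydroxy-5-methoxybenzaldehyde | COc1cc(Br)c(O)c(C=O)c1 | intermediate
3 | 3-bromo-2,5-dimethoxybenzaldehyde | COc1cc(Br)c(OC)c(C=O)c1 | intermediate
4 | 3-bromo-2,5-dimethoxyphenyl formate (not isolated) | COc1cc(Br)c(OC)c(OC=O)c1 | intermediate
5 | 3-bromo-2,5-dimethoxyphenol | COc1cc(Br)c(OC)c(O)c1 | intermediate
6 | 1-(benzyloxy)-3-bromo-2,5-dimethoxybenzene | COc1cc(Br)c(OC)c(OCc2ccccc2)c1 | intermediate
7 | 1,13-tetradecadiene | C=CCCCCCCCCCCCC=C | starting material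
8 | B-(tetradec-13-en-1-yl)-9-borabicyclo[3.3.1]nonane (not isolated) | C=CCCCCCCCCCCCCB1C2CCCC1CCC2 | intermediate
9 | 1-(benzyloxy)-2,5-dimethoxy-3-(tetradec-13-en-1-yl)benzene | COc1cc(OCc2ccccc2)c(OC)c(CCCCCCCCCCCCC=C)c1 | intermediate
10 | 3-bromo-5-methoxyphenol | COc1cc(O)cc(Br)c1 | starting material
11 | B-{14-[3-(benzyloxy)-2,5-dimethoxyphenyl]tetradecyl}-9-borabicyclo[3.3.1]nonane (not isolated) | COc1cc(OCc2ccccc2)c(OC)c(CCCCCCCCCCCCCCB2C3CCCC2CCC3)c1 | intermediate
12 | 3-{14-[3-(benzyloxy)-2,5-dimethoxyphenyl]tetradecyl}-5-methoxyphenol | COc1cc(O)cc(CCCCCCCCCCCCCCc2cc(OC)cc(OCc3ccccc3)c2OC)c1 | intermediate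
13 | 3-{14-[3-(benzyloxy)-2,5-dimethoxyphenyl]tetradecyl}-5-methoxyphenyl N-isopropylcarbamate | COc1cc(OC(=O)NC(C)C)cc(CCCCCCCCCCCCCCc2cc(OC)cc(OCc3ccccc3)c2OC)c1 | intermediate
14 | N-(tert-butyldimethylsilyl) derivative of carbamate 13 (not isolated) | COc1cc(OC(=O)N(C(C)C)[Si](C)(C)C(C)(C)C)cc(CCCCCCCCCCCCCCc2cc(OC)cc(OCc3ccccc3)c2OC)c1 | intermediate
15 | aryllithium from 14, lithium on the ring A carbon between the methoxy and carbamate oxygens (not isolated) | [Li]c1c(OC)cc(CCCCCCCCCCCCCCc2cc(OC)cc(OCc3ccccc3)c2OC)cc1OC(=O)N(C(C)C)[Si](C)(C)C(C)(C)C | intermediate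
16 | N-(tert-butyldimethylsilyl) derivative of silyl carbamate 17 (not isolated) | COc1cc(CCCCCCCCCCCCCCc2cc(OC)cc(OCc3ccccc3)c2OC)cc(OC(=O)N(C(C)C)[Si](C)(C)C(C)(C)C)c1[Si](C)(C)C | intermediate
17 | 5-{14-[3-(benzyloxy)-2,5-dimethoxyphenyl]tetradecyl}-3-methoxy-2-(trimethylsilyl)phenyl N-isopropylcarbamate | COc1cc(CCCCCCCCCCCCCCc2cc(OC)cc(OCc3ccccc3)c2OC)cc(OC(=O)NC(C)C)c1[Si](C)(C)C | intermediate
18 | 5-{14-[3-(benzyloxy)-2,5-dimethoxyphenyl]tetradecyl}-3-methoxy-2-(trimethylsilyl)phenol (not isolated) | COc1cc(CCCCCCCCCCCCCCc2cc(OC)cc(OCc3ccccc3)c2OC)cc(O)c1[Si](C)(C)C | intermediate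
19 | 5-{14-[3-(benzyloxy)-2,5-dimethoxyphenyl]tetradecyl}-3-methoxy-2-(trimethylsilyl)phenyl trifluoromethanesulfonate | COc1cc(CCCCCCCCCCCCCCc2cc(OC)cc(OCc3ccccc3)c2OC)cc(OS(=O)(=O)C(F)(F)F)c1[Si](C)(C)C | intermediate
20 | 5-[14-(3-hydroxy-2,5-dimethoxyphenyl)tetradecyl]-3-methoxy-2-(trimethylsilyl)phenyl trifluoromethanesulfonate | COc1cc(CCCCCCCCCCCCCCc2cc(OC)cc(O)c2OC)cc(OS(=O)(=O)C(F)(F)F)c1[Si](C)(C)C | intermediate
21 | cesium 2,5-dimethoxy-3-[14-(3-methoxy-4,5-didehydrophenyl)tetradecyl]phenoxide, the ring A aryne (not isolated) | COC1=CC(CCCCCCCCCCCCCCc2cc(OC)cc([O-])c2OC)=CC#C1.[Cs+] | intermediate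
22 | trimethyl ether of the target macrocycle | COc1cc2cc(c1)Oc1cc(OC)cc(c1OC)CCCCCCCCCCCCCC2 | intermediate
23 | target macrocycle CNP0393720.0 | Oc1cc2cc(c1)Oc1cc(O)cc(c1O)CCCCCCCCCCCCCC2 | target

**Step count and risks**
Total step count: 12. Longest linear sequence: 12 steps (1 to 23).

Steps most likely to fail:

1. Step 11. Ring closure may lose to intermolecular phenoxide–aryne addition (oligomers), or the aryne may be quenched by fluoride or traces of water before the chain end reaches it. The fallback replaces the aryne by an intramolecular Ullmann diaryl ether coupling; it sets out from 9 and comes back at 22. Alkene 9 is hydroborated to borane 11 as in step 6 and coupled (Pd(dppf)Cl2, aq. NaOH, THF, 65 °C) with a threefold excess of commercial 3,5-dibromoanisole to give the monobromide 1-(benzyloxy)-3-[14-(3-bromo-5-methoxyphenyl)tetradecyl]-2,5-dimethoxybenzene F1. The benzyl ether is cleaved with BCl3 and pentamethylbenzene in CH2Cl2 at −78 °C, which should leave the aryl bromide and methyl ethers alone, to give 3-[14-(3-bromo-5-methoxyphenyl)tetradecyl]-2,5-dimethoxyphenol F2. Slow addition of F2 to CuI, N,N-dimethylglycine and Cs2CO3 in dioxane at 100 °C (about 2 mM) should close the same O–C5 bond and give 22.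

2. Step 8. The base may also lithiate ring B between its benzyloxy and methoxy groups, or the carbamoyl group may migrate to carbon (anionic ortho-Fries shift) if the aryllithium warms before the silyl quench. The fallback silylates ring A before ring B is attached; it sets out from 10 and borane 8 and comes back at 18. Coupling of 8 with 10 under the conditions of step 6 should give 3-methoxy-5-(tetradec-13-en-1-yl)phenol F3. Diethylcarbamoyl chloride with K2CO3 in MeCN at reflux gives 3-methoxy-5-(tetradec-13-en-1-yl)phenyl N,N-diethylcarbamate F4, which is stable to aqueous base. s-BuLi and TMEDA in THF at −78 °C give the aryllithium between the two oxygens F5, and TMSCl gives 3-methoxy-5-(tetradec-13-en-1-yl)-2-(trimethylsilyl)phenyl N,N-diethylcarbamate F6. Hydroboration with 9-BBN gives the B-alkyl-9-BBN adduct F7, and Suzuki coupling with 6 as in step 5 gives 5-{14-[3-(benzyloxy)-2,5-dimethoxyphenyl]tetradecyl}-3-methoxy-2-(trimethylsilyl)phenyl N,N-diethylcarbamate F8. LiAlH4 in THF cleaves the carbamate reductively to phenol 18, here isolated, which is triflated with PhNTf2 and DBU in MeCN as in the second half of step 9 to give 19.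

3. Step 10. Hydrogenolysis may stall, or palladium may reductively cleave the C–OTf bond alongside the benzyl ether. The fallback removes the benzyl group before the triflate exists and unmasks the phenoxide in the cyclisation flask; it sets out from 17 and comes back at 22. Hydrogenolysis of 17 (H2, Pd/C, EtOAc) gives 5-[14-(3-hydroxy-2,5-dimethoxyphenyl)tetradecyl]-3-methoxy-2-(trimethylsilyl)phenyl N-isopropylcarbamate F9. TBSCl and imidazole in DMF give its ring B tert-butyldimethylsilyl ether F10. DBU and Et2NH in MeCN, then PhNTf2, give by way of the ring A phenol F11 the silyl ether triflate 5-{14-[3-(tert-butyldimethylsilyloxy)-2,5-dimethoxyphenyl]tetradecyl}-3-methoxy-2-(trimethylsilyl)phenyl trifluoromethanesulfonate F12. Under the CsF conditions of step 11, fluoride should first cleave the labile aryl silyl ether to the cesium phenoxide of 20 F13 and then generate aryne 21, which closes to 22.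

**Further compounds**
F1 | step 11 | 1-(benzyloxy)-3-[14-(3-bromo-5-methoxyphenyl)tetradecyl]-2,5-dimethoxybenzene | COc1cc(Br)cc(CCCCCCCCCCCCCCc2cc(OC)cc(OCc3ccccc3)c2OC)c1
F2 | step 11 | 3-[14-(3-bromo-5-methoxyphenyl)tetradecyl]-2,5-dimethoxyphenol | COc1cc(Br)cc(CCCCCCCCCCCCCCc2cc(OC)cc(O)c2OC)c1
F3 | step 8 | 3-methoxy-5-(tetradec-13-en-1-yl)phenol | COc1cc(O)cc(CCCCCCCCCCCCC=C)c1
F4 | step 8 | 3-methoxy-5-(tetradec-13-en-1-yl)phenyl N,N-diethylcarbamate | CCN(CC)C(=O)Oc1cc(OC)cc(CCCCCCCCCCCCC=C)c1
F5 | step 8 | 2-lithio derivative of F4 (in the flask) | [Li]c1c(OC)cc(CCCCCCCCCCCCC=C)cc1OC(=O)N(CC)CC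
F6 | step 8 | 3-methoxy-5-(tetradec-13-en-1-yl)-2-(trimethylsilyl)phenyl N,N-diethylcarbamate | COc1cc(CCCCCCCCCCCCC=C)cc(OC(=O)N(CC)CC)c1[Si](C)(C)C
F7 | step 8 | B-alkyl-9-BBN adduct of F6 (in the flask) | COc1cc(CCCCCCCCCCCCCCB2C3CCCC2CCC3)cc(OC(=O)N(CC)CC)c1[Si](C)(C)C
F8 | step 8 | 5-{14-[3-(benzyloxy)-2,5-dimethoxyphenyl]tetradecyl}-3-methoxy-2-(trimethylsilyl)phenyl N,N-diethylcarbamate | COc1cc(CCCCCCCCCCCCCCc2cc(OC)cc(OCc3ccccc3)c2OC)cc(OC(=O)N(CC)CC)c1[Si](C)(C)C
F9 | step 10 | 5-[14-(3-hydroxy-2,5-dimethoxyphenyl)tetradecyl]-3-methoxy-2-(trimethylsilyl)phenyl N-isopropylcarbamate | COc1cc(CCCCCCCCCCCCCCc2cc(OC)cc(O)c2OC)cc(OC(=O)NC(C)C)c1[Si](C)(C)C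
F10 | step 10 | 5-{14-[3-(tert-butyldimethylsilyloxy)-2,5-dimethoxyphenyl]tetradecyl}-3-methoxy-2-(trimethylsilyl)phenyl N-isopropylcarbamate | COc1cc(CCCCCCCCCCCCCCc2cc(OC)cc(O[Si](C)(C)C(C)(C)C)c2OC)cc(OC(=O)NC(C)C)c1[Si](C)(C)C
F11 | step 10 | 5-{14-[3-(tert-butyldimethylsilyloxy)-2,5-dimethoxyphenyl]tetradecyl}-3-methoxy-2-(trimethylsilyl)phenol (in the flask) | COc1cc(CCCCCCCCCCCCCCc2cc(OC)cc(O[Si](C)(C)C(C)(C)C)c2OC)cc(O)c1[Si](C)(C)C
F12 | step 10 | 5-{14-[3-(tert-butyldimethylsilyloxy)-2,5-dimethoxyphenyl]tetradecyl}-3-methoxy-2-(trimethylsilyl)phenyl trifluoromethanesulfonate | COc1cc(CCCCCCCCCCCCCCc2cc(OC)cc(O[Si](C)(C)C(C)(C)C)c2OC)cc(OS(=O)(=O)C(F)(F)F)c1[Si](C)(C)C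
F13 | step 10 | cesium phenoxide of 20 (in the flask) | COc1cc(CCCCCCCCCCCCCCc2cc(OC)cc([O-])c2OC)cc(OS(=O)(=O)C(F)(F)F)c1[Si](C)(C)C.[Cs+]
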